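## Retrosynthetic overview

- **Numbering (cladiellin type):** ring A = cyclohexane C1, C10–C14. Ring B = tetrahydrofuran O–C2–C1–C10–C9. Ring C = ε-lactone C3–O–C16(=O)–C15–C14–C1–C2. Ring D = oxonane O–C2–C3–C4–C5–C6–C7–C8–C9. C6 bears OMe, C7 OH/Me, C11 OAc/Me.
- **Endgame:** 25 ⇒ (O-methylation) diol 24 ⇒ cut C6–C7 of ring D by a reductive carbonyl coupling (SmI2 pinacol) ⇒ tricyclic keto aldehyde 22 (rings A, B, C) with a 3-oxopropyl arm on C3 and an acetonyl arm on C9.
- **Enabling feature:** C6 and C7 are neighbouring ring D atoms that both carry oxygen and lie opposite the ring oxygen. Their arms start at C3 and C9, which stand cis on ring B. Ring C holds the C3 arm, and the ring B oxygen is β to C7, so it can share one samarium ion with O7.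
- **Rings C and B:** ring C ⇒ chelate-controlled Grignard addition at C3 plus oxidative lactonisation. Ring B, C10 and C11–O ⇒ intramolecular hetero-Diels–Alder reaction of a C2–O–CH=CH–COMe unit with the C10=C11 bond of carvone-derived ring A. The temporary dihydropyran is ozonised later to the C11 acetate and a C9 aldehyde.
- **Order of ring formation:** A (from (R)-carvone) → B (together with the temporary dihydropyran) → C → D.

Key step: step 13

Remark: (1-methoxyethyl)triphenylphosphonium chloride and the other unnumbered reagents are taken as purchasable; locants in the names follow the numbering above.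

## Route

Step 1
Reactants: 1 (R)-(−)-carvone; 2 3-(trimethylsilyl)prop-2-ynal
Product: 3 anti-aldol adduct (5R,6R)-6-[(1S)-1-hydroxy-3-(trimethylsilyl)prop-2-ynyl]carvone
Conditions: LDA, THF, −78 °C; 2, −78 °C; AcOH
Reagents that add atoms: none
Why: Kinetic α'-deprotonation and aldol addition through a Zimmerman–Traxler chair, in which the aldehyde enters anti to the isopropenyl group (C1 trans to C14) and the ring-fixed E-enolate gives the anti aldol (C2).

Step 2
Reactants: 3 anti-aldol adduct
Product: 4 tosylhydrazone of 3
Conditions: TsNHNH2, MeOH, 40 °C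
Reagents that add atoms: p-toluenesulfonyl hydrazide Cc1ccc(cc1)S(=O)(=O)NN
Why: Hydrazone condensation at the only ketone, run without added acid or base so that the β-hydroxy group and C1 are not disturbed.

Step 3
Reactants: 4 tosylhydrazone
Product: 6 (1S)-1-[(1R,6R)-3-methyl-6-(prop-1-en-2-yl)cyclohex-2-enyl]-3-(trimethylsilyl)prop-2-yn-1-ol, via allylic diazene 5 (not isolated)
Conditions: catecholborane (3 equiv), CHCl3, −42 → 0 °C; NaOAc·3H2O, reflux
Reagents that add atoms: none
Why: Alkene-transposing reduction of an enone tosylhydrazone, in which diazene 5 loses N2 in a retro-ene step that puts H on C12 and moves the double bond to C10=C11 without touching C1, C2 or C14.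

Step 4
Reactants: 6 propargylic alcohol; 7 but-3-yn-2-one
Product: 8 (E)-β-alkoxy enone (C2–O–CH=CH–COMe)
Conditions: PMe3 (10 mol %), CH2Cl2, 0 °C → rt
Reagents that add atoms: none
Why: Phosphine-catalysed oxa-Michael addition of a secondary alcohol to an ynone, which gives the (E)-vinylogous ester under neutral conditions.

Step 5
Reactants: 8 (E)-β-alkoxy enone
Product: 9 tricyclic dihydropyran (rings A and B plus temporary O–C7=C8 ring; 9-epi)
Conditions: MeAlCl2 (1.2 equiv), CH2Cl2, −78 → −30 °C; Et3N, aq. NaHCO3
Reagents that add atoms: none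
Why: Proposed new method: MeAlCl2 on the C7 carbonyl oxygen turns the β-alkoxy enone into a 1-oxadiene (vinylogous oxocarbenium ion) whose C9 is attacked by the less substituted alkene carbon C10 (five-membered closure of ring B on the face of ring A that carries C2), while the aluminium enolate oxygen collapses on the developing tertiary cation at C11 from the same face, so that C9–C10 and C11–O form suprafacially and C10 and C11 get the target configuration, with C9 set cis to C11 (9-epi, corrected in step 10) because only this mode gives an unstrained cis-fused dihydropyran; the closest known reaction types are the intramolecular inverse-electron-demand hetero-Diels–Alder reaction of alkylidene-1,3-dicarbonyl compounds with trisubstituted alkenes and the Lewis-acid-induced addition of alkenes to enones.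

Step 6
Reactants: 9 tricyclic dihydropyran
Product: 10 primary alcohol with free ethynyl group (C15 set)
Conditions: 9-BBN (1.3 equiv), THF, 0 °C → rt; NaOH, H2O2, MeOH–H2O, rt
Reagents that add atoms: hydrogen peroxide OO
Why: Hydroboration–oxidation in which 9-BBN takes only the 1,1-disubstituted alkene, attacking the rotamer with H14 eclipsing the double bond from the side away from C1 (the sense known for 2-substituted isopropenylcyclohexanes of the isopulegol type, sets C15), while the alkaline methanolic work-up also protodesilylates the alkyne.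

Step 7
Reactants: 10 alkynyl alcohol
Product: 12 C3 methyl ketone, via vinylsilane 11 (not isolated)
Conditions: [Cp*Ru(MeCN)3]PF6 (2 mol %), (EtO)3SiH, CH2Cl2, 0 °C → rt; KF, KHCO3, H2O2, THF–MeOH, rt
Reagents that add atoms: hydrogen peroxide OO
Why: Markovnikov alkyne hydrosilylation followed by Tamao–Fleming oxidation amounts to a non-acidic alkyne hydration that spares the enol ether.

Step 8
Reactants: 12 C3 methyl ketone; 13 (3-bromopropoxy)(tert-butyl)dimethylsilane
Product: 15 C3 tertiary alcohol/C16 primary alcohol diol, via Grignard reagent 14 (not isolated)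
Conditions: 13, Mg, THF, 40 °C; 12, THF, −78 → −20 °C (3 equiv of 14); H2O
Reagents that add atoms: none
Why: Cram-chelate Grignard addition in which magnesium bridges the ring B oxygen and the C3 carbonyl oxygen, so the alkyl group enters from the side of H2, away from C1, and sets C3.

Step 9
Reactants: 15 diol
Product: 17 tetracyclic ε-lactone (rings A, B, C plus dihydropyran), via lactol 16 (not isolated)
Conditions: Ag2CO3 on Celite (excess), toluene, reflux
Reagents that add atoms: none
Why: Fétizon oxidative lactonisation in which the neutral reagent oxidises the primary alcohol to the aldehyde, the nearby tertiary C3 hydroxyl closes lactol 16, and this is oxidised on to ring C without touching the enol ether or C15.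

Step 10
Reactants: 17 tetracyclic lactone
Product: 19 C11 acetate/C9 carbaldehyde (C9 as in the target), via 9-epi aldehyde 18 (not isolated)
Conditions: O3, CH2Cl2, −78 °C; Me2S; DBU (20 mol %), CH2Cl2, rt
Reagents that add atoms: ozone [O-][O+]=O
Why: Ozonolysis of the only C=C bond, an enol ether, turns C7 and its methyl group into the acetate already bound to O–C11 and C8 into an aldehyde, after which DBU epimerises the α-alkoxy aldehyde through its enolate to the more stable isomer with C8 trans to C11, which corrects C9.

Step 11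
Reactants: 19 aldehyde
Product: 21 acetonyl ketone with free C6 primary alcohol, via methyl enol ether 20 (not isolated)
Conditions: (1-methoxyethyl)triphenylphosphonium chloride, NaHMDS, THF, −78 → 0 °C; 1 M HCl, THF, rt
Reagents that add atoms: (1-methoxyethyl)triphenylphosphonium chloride COC(C)[P+](c1ccccc1)(c1ccccc1)c1ccccc1.[Cl-]; water O
Why: Wittig alkoxyolefination and hydrolysis (aldehyde to homologous methyl ketone), in which the ylide attacks only the aldehyde and dilute acid cleaves enol ether 20 and the primary silyl ether while the hindered lactone and tertiary acetate stay.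

Step 12
Reactants: 21 keto alcohol
Product: 22 tricyclic keto aldehyde
Conditions: Dess–Martin periodinane, CH2Cl2, rt
Reagents that add atoms: none
Why: Dess–Martin oxidation of the only free hydroxyl group, mild enough for the β-alkoxy ketone.

Step 13
Reactants: 22 tricyclic keto aldehyde
Product: 24 tetracyclic (6R,7R)-diol, via samarium ketyl 23 (not isolated)
Conditions: SmI2 (3 equiv, 0.1 M in THF), slow addition of 22 (final 0.002 M), THF, −78 → 0 °C; aq. NaHCO3
Reagents that add atoms: none
Why: SmI2 reduces the more easily reduced C6 aldehyde to ketyl 23, whose carbon adds to the C7 ketone held on the same trivalent samarium ion, and a second electron and work-up give the diol. The closest known reaction type is the SmI2 keto aldehyde pinacol cyclisation used for medium and large rings. Ring D closes in the 9-exo-trig mode, helped by the cis arms on ring B and by ring C, which fixes the C2–C3 rotamer so that C4 points under ring B towards C9. C7 is controlled by the C7=O group lying syn to the ring B oxygen (ketone rotamer preference plus O7–Sm–O chelation), because the tethered ketyl can then reach only the inner face and the hydroxyl ends on the exposed face (7R). C6 is controlled by the samarium bridge keeping O6 and O7 gauche while the nine-membered ring prefers a large C5–C6–C7–C8 torsion, which should give the trans (threo) diol (6R), the sense usual for pinacol closures of eight-membered and larger rings. The step needs cyclisation to win over dimerisation or simple reduction, and carbonyl over ester reduction; high dilution with slow addition secures the first, and the inertness of the lactone and acetate to additive-free SmI2, together with the absence of any α-heteroatom at C5 or C8, secures the second.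

Step 14
Reactants: 24 diol
Product: 25 CNP0238771.1 (target)
Conditions: MeOTf (1.5 equiv), 2,6-di-tert-butyl-4-methylpyridine, CH2Cl2, 0 °C → rt
Reagents that add atoms: methyl trifluoromethanesulfonate COS(=O)(=O)C(F)(F)F
Why: Non-basic O-alkylation in which the secondary C6 hydroxyl reacts far faster than the tertiary C7 hydroxyl, and neither the acetate nor the lactone can migrate or open.

## Compound list

1 | (R)-(−)-carvone | C=C(C)[C@@H]1CC=C(C)C(=O)C1 | starting material
2 | 3-(trimethylsilyl)prop-2-ynal | C[Si](C)(C)C#CC=O | starting material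
3 | anti-aldol adduct | C=C(C)[C@@H]1CC=C(C)C(=O)[C@H]1[C@H](O)C#C[Si](C)(C)C | intermediate
4 | tosylhydrazone of 3 | C=C(C)[C@@H]1CC=C(C)C(=NNS(=O)(=O)c2ccc(C)cc2)[C@H]1[C@H](O)C#C[Si](C)(C)C | intermediate
5 | allylic diazene (C10 unassigned) | C=C(C)[C@@H]1CC=C(C)C(N=N)[C@H]1[C@H](O)C#C[Si](C)(C)C | intermediate
6 | transposed homoallylic propargylic alcohol | C=C(C)[C@@H]1CCC(C)=C[C@H]1[C@H](O)C#C[Si](C)(C)C | intermediate
7 | but-3-yn-2-one | CC(=O)C#C | starting material
8 | (E)-β-alkoxy enone | C=C(C)[C@@H]1CCC(C)=C[C@H]1[C@H](O/C=C/C(C)=O)C#C[Si](C)(C)C | intermediate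
9 | tricyclic dihydropyran (9-epi) | C[Si](C)(C)C#C[C@H]1O[C@@H]2C=C(C)O[C@]3(C)CC[C@@H](C(C)=C)[C@H]1[C@H]23 | intermediate
10 | C16 primary alcohol, terminal alkyne | C#C[C@H]1O[C@@H]2C=C(C)O[C@]3(C)CC[C@@H]([C@@H](C)CO)[C@H]1[C@H]23 | intermediate
11 | 1-(triethoxysilyl)vinyl compound | C=C([Si](OCC)(OCC)OCC)[C@H]1O[C@@H]2C=C(C)O[C@]3(C)CC[C@@H]([C@@H](C)CO)[C@H]1[C@H]23 | intermediate
12 | C3 methyl ketone | CC(=O)[C@H]1O[C@@H]2C=C(C)O[C@]3(C)CC[C@@H]([C@@H](C)CO)[C@H]1[C@H]23 | intermediate
13 | (3-bromopropoxy)(tert-butyl)dimethylsilane | CC(C)(C)[Si](C)(C)OCCCBr | starting material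
14 | 3-(tert-butyldimethylsilyloxy)propylmagnesium bromide | CC(C)(C)[Si](C)(C)OCCC[Mg]Br | intermediate
15 | C3/C16 diol | CC(C)(C)[Si](C)(C)OCCC[C@](C)(O)[C@H]1O[C@@H]2C=C(C)O[C@]3(C)CC[C@@H]([C@@H](C)CO)[C@H]1[C@H]23 | intermediate
16 | seven-membered lactol (C16 unassigned) | CC(C)(C)[Si](C)(C)OCCC[C@]2(C)OC(O)[C@H](C)[C@@H]3CC[C@@]5(C)OC(C)=C[C@H]4O[C@H]2[C@@H]3[C@H]45 | intermediate
17 | tetracyclic ε-lactone | CC(C)(C)[Si](C)(C)OCCC[C@]2(C)OC(=O)[C@H](C)[C@@H]3CC[C@@]5(C)OC(C)=C[C@H]4O[C@H]2[C@@H]3[C@H]45 | intermediate
18 | 9-epi acetate aldehyde | CC(C)(C)[Si](C)(C)OCCC[C@]2(C)OC(=O)[C@H](C)[C@@H]3CC[C@@](C)(OC(C)=O)[C@@H]4[C@H]3[C@@H]2O[C@@H]4C=O | intermediate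
19 | acetate aldehyde, C9 as in the target | CC(C)(C)[Si](C)(C)OCCC[C@]2(C)OC(=O)[C@H](C)[C@@H]3CC[C@@](C)(OC(C)=O)[C@@H]4[C@H]3[C@@H]2O[C@H]4C=O | intermediate
20 | methyl enol ether (E/Z mixture) | CC(C)(C)[Si](C)(C)OCCC[C@]2(C)OC(=O)[C@H](C)[C@@H]3CC[C@@](C)(OC(C)=O)[C@@H]4[C@H]3[C@@H]2O[C@H]4C=C(C)OC | intermediate
21 | keto alcohol | OCCC[C@]2(C)OC(=O)[C@H](C)[C@@H]3CC[C@@](C)(OC(C)=O)[C@@H]4[C@H]3[C@@H]2O[C@H]4CC(C)=O | intermediate
22 | tricyclic keto aldehyde | O=CCC[C@]2(C)OC(=O)[C@H](C)[C@@H]3CC[C@@](C)(OC(C)=O)[C@@H]4[C@H]3[C@@H]2O[C@H]4CC(C)=O | intermediate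
23 | C6 samarium ketyl | [O-][CH]CC[C@]2(C)OC(=O)[C@H](C)[C@@H]3CC[C@@](C)(OC(C)=O)[C@@H]4[C@H]3[C@@H]2O[C@H]4CC(C)=O.[Sm+3].[I-].[I-] | intermediate
24 | tetracyclic (6R,7R)-diol | O[C@@H]1CC[C@]2(C)OC(=O)[C@H](C)[C@@H]3CC[C@@](C)(OC(C)=O)[C@@H]4[C@H]3[C@@H]2O[C@H]4C[C@@]1(C)O | intermediate
25 | CNP0238771.1 | CO[C@@H]1CC[C@]2(C)OC(=O)[C@H](C)[C@@H]3CC[C@@](C)(OC(C)=O)[C@@H]4[C@H]3[C@@H]2O[C@H]4C[C@@]1(C)O | target

## Step count and risks

Total step count: 14. Longest linear sequence: 14 (from 1).

**Step 5.** The developing C11 cation may lose a proton before the enolate oxygen closes, or the Lewis acid may not activate the vinylogous ester enough.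
- The fallback sets out from 8. CF3CO2H in CH2Cl2 brings about the known acid-promoted Prins cyclisation of a vinylogous ester with loss of a C12 proton. This gives the ring A/B acetonyl ether with a C11=C12 double bond F1.
- p-TsOH in hot toluene then equilibrates C9 by retro-oxa-Michael/oxa-Michael addition. It also adds the enol oxygen of the C7 ketone to the protonated alkene, which is the known acid cyclisation of δ,ε-unsaturated ketones to dihydropyrans.
- Only the 9-epimer can close without strain, so the sequence comes back to the route at 9.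

**Step 13.** Facial selectivity at C6 or C7 may be poor, or the aldehyde may simply be reduced or couple between two molecules.
- The fallback sets out from 22. Wittig methylenation of both carbonyl groups (Ph3P=CH2, THF, −78 → 0 °C) gives the diene F2.
- Ring-closing metathesis with the second-generation Grubbs catalyst in dilute hot toluene closes ring D as the (Z)-C6=C7 oxonene F3.
- OsO4/NMO adds from the exposed face to give the cis-diol F4, the C6 epimer of 24.
- Dess–Martin oxidation of the secondary alcohol gives the C6 ketol F5.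
- Corey–Bakshi–Shibata reduction ((S)-Me-CBS oxazaborolidine, BH3·SMe2, large group = C7) comes back to the route at 24.

**Step 9.** Closure of the lactol from the hindered tertiary hydroxyl may be too slow, so the oxidation stops at the aldehyde.
- The fallback sets out from 15. Oxidation with (n-Pr)4N[RuO4]/NMO·H2O in MeCN takes the primary alcohol to the hydroxy acid F6.
- F6 is closed by mixed-anhydride lactonisation (2-methyl-6-nitrobenzoic anhydride, DMAP, toluene, slow addition), which comes back to the route at 17.

Further compounds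
F1 | step 5 | ring A/B acetonyl ether with C11=C12 double bond (C9 unassigned) | C[Si](C)(C)C#C[C@H]1OC(CC(C)=O)[C@@H]2C(C)=CC[C@@H](C(C)=C)[C@H]12
F2 | step 13 | tricyclic diene (but-3-enyl on C3, methallyl on C9) | C=CCC[C@]2(C)OC(=O)[C@H](C)[C@@H]3CC[C@@](C)(OC(C)=O)[C@@H]4[C@H]3[C@@H]2O[C@H]4CC(C)=C
F3 | step 13 | (Z)-C6=C7 oxonene | C/C1=C/CC[C@]2(C)OC(=O)[C@H](C)[C@@H]3CC[C@@](C)(OC(C)=O)[C@@H]4[C@H]3[C@@H]2O[C@H]4C1
F4 | step 13 | cis-diol (6-epi-24) | O[C@H]1CC[C@]2(C)OC(=O)[C@H](C)[C@@H]3CC[C@@](C)(OC(C)=O)[C@@H]4[C@H]3[C@@H]2O[C@H]4C[C@@]1(C)O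
F5 | step 13 | C6 ketone/C7 tertiary alcohol (ketol) | O=C1CC[C@]2(C)OC(=O)[C@H](C)[C@@H]3CC[C@@](C)(OC(C)=O)[C@@H]4[C@H]3[C@@H]2O[C@H]4C[C@@]1(C)O
F6 | step 9 | C16 carboxylic acid/C3 tertiary alcohol | CC(C)(C)[Si](C)(C)OCCC[C@](C)(O)[C@H]1O[C@@H]2C=C(C)O[C@]3(C)CC[C@@H]([C@@H](C)C(=O)O)[C@H]1[C@H]23
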